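Per day, as a fraction of the charge, the electrophile of the midnight run falls at a nearly steady pace from 4.00 d on, and that pace, as read from the readings, is the quantity carried here.

| flask | electrophile | free base | gas | remark | time |
|---|---|---|---|---|---|
| midnight | 0.050 M | 0.028 M | 19 mM (held) | run made earlier |  |
| north-west | 0.050 M | 0.0150 M | 19 mM (held) |  | 10 d |
| north-east | 0.050 M | 0.0190 M | 19 mM (held) |  | 10 d |

midnight run (percent of the electrophile charged)

| time / d | electrophile / % | target / % |
|---|---|---|
| 1.25 | 94 | 4 |
| 3.00 | 83 | 10 |
| 4.00 | 76 | 17 |
| 6.00 | 65 | 25 |
| 8.00 | 50 | 28 |
| 10.0 | 38 | 32 |

(each reading ± 1.5 percentage points)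

- at the start none of the gas is in solution
- no earlier run changes the charge of free base; that part of a forecast is a guess

- part of the electrophile that has reacted at the end, north-west
- part of the electrophile that has reacted at the end, north-east
- what raising the concentration of free base from its lowest to its highest value here does to the part of the electrophile that has reacted (changes below 5 percentage points count as none) (it falls / no change / it rises)

- First instants: no gas is in solution at the start, and by 1.25 d the midnight flask has lost 6.00% of its electrophile.
- Middle: the midnight readings from 4.00 d on give 0.0607 d⁻¹ as the burn rate, the fraction of charged electrophile lost divided by the time elapsed. The first reading gives a lower 0.0480 d⁻¹.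
- End: by 10.0 d the midnight flask has lost 62.0%, more than its free base charge of 56.0% of the electrophile, and the burn rate at that reading is still 0.0620 d⁻¹.
- What is about to matter: north-west charges free base at 30.0% of the electrophile and north-east at 38.0%.
- My own reckoning treats free base as a small correction to the burn rate and sets that correction to zero, which is a guess, as no earlier run changes that charge. Both flasks then stand at 60.7%, with no change between them.
- The forecast differs: it scales the midnight loss with the free base charge, moves the results slightly back towards that loss, and gives 36% for north-west and 44% for north-east, so its answer on raising free base is "it rises"; in its own words, “The order in base is a guess”.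
- North-west gives 59.0% and north-east 59.0%, so no change (difference 0.016 percentage points); north-west's burn rate is 0.0590 d⁻¹, beside the 0.0607 d⁻¹ read from midnight.

    electrophile + nucleophile → acid set free + target (k = 1.10 L mol⁻¹ h⁻¹)
    nucleophile + acid set free ⇌ protonated nucleophile, settled at all times (K = 83000 L mol⁻¹)
    acid set free + free base ⇌ salt of the base (K = 200 L mol⁻¹, k = 1.20 L mol⁻¹ h⁻¹)
    gas ⇌ nucleophile, rate k4*(csat - [nucleophile]) (kL = 0.0170 h⁻¹)
    free base + target → over-reaction product (k = 0.270 L mol⁻¹ h⁻¹)

- In north-west at 10.0 d, free base is used 68 times faster by the path from target to over-reaction product than by the forward step to salt of the base, and neither path appreciably changes the part reacted. The neighbour with 0.025 M of free base has the same burn rate, 0.0590 d⁻¹, with 59.0% reacted and 23.8% as over-reaction product, against 15.8% in north-west.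

The data are simulated with made-up constants.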